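The constants used here are those of an exercise; the run is a simulation.

Which flask, the hot one or the cool one, holds more target after the same time, and how much in each?

    substrate → intermediate (k1 = 2.1 × 10⁻⁴ s⁻¹, Ea1 = 97.0 kJ mol⁻¹)
    first nucleophile + intermediate → target (k2 = 1.6 M⁻¹ s⁻¹, Ea2 = 47.0 kJ mol⁻¹)
    second nucleophile + intermediate → other capture product (k3 = 12 M⁻¹ s⁻¹, Ea3 = 37.0 kJ mol⁻¹)
    substrate + target → side product A (k4 = 0.0022 M⁻¹ s⁻¹, Ea4 = 55.0 kJ mol⁻¹)
    second nucleophile ⇌ dormant form (K5 = 5.0, k5 = 5.7 × 10⁻⁵ s⁻¹, Ea5 = 102 kJ mol⁻¹, ΔH5 = 1.00 kJ mol⁻¹)
    intermediate → side product B (k6 = 1.7 × 10⁻⁴ s⁻¹, Ea6 = 115 kJ mol⁻¹)
    (constants at 60 °C)

| flask | substrate | first nucleophile | second nucleophile | temperature | time |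
|---|---|---|---|---|---|
| dawn | 0.50 M | 0.350 M | 0.300 M | 80 °C | 50 min |
| noon | 0.50 M | 0.350 M | 0.300 M | 60 °C | 50 min |

- a species is counted by the substrate in it: one side product A counts as two
- at 60 °C the constants are as listed, elsewhere as the activation energies and enthalpies make them

- the best flask by amount of target, in percent of the substrate charged; "all alike" if 1.5 percentage points covers them all (dawn / noon / all alike)
- amount of target at the end, in percent of the substrate charged, dawn
- amount of target at the end, in percent of the substrate charged, noon

The substrate is the limiting reagent, since the two nucleophiles together, at 0.650 M, exceed its 0.50 M. Its ledger has four entries: unopened substrate, other capture product, target, and side product A, where each target lost takes one more substrate with it. Side product B hardly counts at noon, its step running at hardly any of the rate of capture by the first nucleophile at its charge.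

The zero of the scale is the statistical split: with equal constants, the intermediate would go to target in proportion to the charges, 53.8% of it. But at noon's temperature the rate constant of the second nucleophile's capture is 7.50 times that of the first nucleophile's. With [first nucleophile] at its charge, noon's two captures therefore run level when [second nucleophile] has fallen to the crossover level, 0.0467 M, the charged first nucleophile divided by that factor. At the start, noon's split sends 13.5% of the intermediate to target. Holding [first nucleophile] at its charge and setting the dormant form aside, the competition integrates: target made equals the crossover level times the logarithm of charged over remaining second nucleophile.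

By the first step alone, noon opens 46.7% of its substrate, or 0.234 M, less than the second nucleophile charged. Reckoned at the starting split, that leaves 0.0978 M of the second nucleophile, so the reckoned target made is 0.0523 M, or 10.5% of the substrate charged. The remaining substrate eats this target as it forms. With target made at an even pace and substrate at its mean level, the loss exponent over the run is 2.53, so a fraction 0.364 survives and the noon entry closes at 3.81%.

Dawn leaves 1.03% of its substrate unopened by the first step alone. Granting the second nucleophile its whole charge, with the dormant form again set aside, the reckoning leaves an excess of 0.200 M of substrate for target and side product A to share. A substrate leaving by the first step adds a target and one leaving into side product A removes a target, so the net gain per substrate is one minus u over one plus u, where u is the rate into side product A over the rate of the first step. Taking the mean target as a quarter of the excess gives u = 0.222, and the dawn entry closes at 25.5%.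

The forecast names dawn, with 20.5% (16.5% to 24.5%) at dawn and 4.4% (3.5% to 5.5%) at noon, on the ground that “later intermediate goes to target”; the dawn entry reckoned here lies higher than that dawn range.

The simulation gives dawn, with target at 19.8% at dawn and 4.07% at noon, against 25.5% and 3.81% reckoned here. In the noon flask, the second nucleophile still stands at 0.0883 M at 50.0 min, above the crossover level of 0.0467 M, and its capture outruns the first nucleophile's by a factor of 2.2, down from 4.2 at 20.7 min. A neighbour of noon charged with 0.075 M of second nucleophile, 1.61 times that level, ends with target at 13.4% and other capture product at 14.1%.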